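The pyranone ring (O1, C2, C3, C4, C4a, C8a) is not closed directly. Ring A carries O1 (at C8a) para to the C6 hydroxyl and ortho to the acyl carbon C4 (at C4a), which is the signature of a dienone–phenol product. The precursor is therefore a spiro p-quinol ether, a 1-oxaspiro[4.5]decadienedione in which O1 and C4 both sit on the future C8a. Acid moves C4 from C8a to C4a: one 1,2-acyl shift expands the five-membered furanone to the six-membered pyranone, aromatises ring A and frees the 6-OH, while C2 (set by asymmetric borylation) is untouched. The spirocycle comes from oxidative dearomatisation of a 3,4,5-trioxygenated aryl β-hydroxy ketone.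

Key step: step 7

Remark: flavanone numbering is used for the ring atoms of 10 and 11; in step 5 the ligand antipode that delivers the 3S boronate is the one used, and 1, 5 and the prenylstannane are taken as commercial.

Step 1
Reactants: 1 3',4',5'-trihydroxyacetophenone
Product: 2 1-[4-hydroxy-3,5-bis(methoxymethoxy)phenyl]ethan-1-one
Conditions: NaH (3.1 equiv), DMF, 0 °C, argon; MOMCl (2.05 equiv), −20 → 0 °C; NH4Cl work-up
Reagents that add atoms: chloromethyl methyl ether COCCl
Why: In the trianion the 4-oxide is conjugated with the para acetyl group and is the least nucleophilic, so the two equivalent 3- and 5-oxides should be alkylated first (Williamson-type O-alkylation under polyanion control), leaving the 4-OH that the later dearomatisation needs.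

Step 2
Reactants: 2 1-[4-hydroxy-3,5-bis(methoxymethoxy)phenyl]ethan-1-one
Product: 3 1-[2-bromo-4-hydroxy-3,5-bis(methoxymethoxy)phenyl]ethan-1-one
Conditions: NBS (1.0 equiv), MeCN, −10 → 0 °C, dark
Reagents that add atoms: N-bromosuccinimide O=C1CCC(=O)N1Br
Why: Electrophilic aromatic bromination: C2 and C6 are the only open ring positions, are equivalent, and each is ortho to one MOM ether and para to the other, so one equivalent of NBS under ionic conditions should stop at the mono-bromide without touching the acetyl methyl group.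

Step 3
Reactants: 3 1-[2-bromo-4-hydroxy-3,5-bis(methoxymethoxy)phenyl]ethan-1-one
Product: 4 1-[4-hydroxy-3,5-bis(methoxymethoxy)-2-(3-methylbut-2-en-1-yl)phenyl]ethan-1-one
Conditions: tributyl(3-methylbut-2-en-1-yl)stannane (1.3 equiv), Pd(PPh3)4 (5 mol %), DMF, 90 °C
Reagents that add atoms: tributyl(3-methylbut-2-en-1-yl)stannane CCCC[Sn](CCCC)(CCCC)CC=C(C)C
Why: Stille cross-coupling: oxidative addition is helped by the ortho acyl group, transfer of the stannane through its α-carbon gives the linear prenyl group, and the free phenol and MOM ethers are inert to neutral Pd(0).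

Step 4
Reactants: 4 1-[4-hydroxy-3,5-bis(methoxymethoxy)-2-(3-methylbut-2-en-1-yl)phenyl]ethan-1-one; 5 4-(methoxymethoxy)benzaldehyde
Product: 6 (E)-1-[4-hydroxy-3,5-bis(methoxymethoxy)-2-(3-methylbut-2-en-1-yl)phenyl]-3-[4-(methoxymethoxy)phenyl]prop-2-en-1-one
Conditions: KOH (50 % aq.), EtOH, rt; NH4Cl work-up
Reagents that add atoms: none
Why: Claisen–Schmidt aldol condensation of the methyl ketone enolate with the non-enolisable aldehyde 5, with dehydration to the conjugated E-enone; MOM ethers and the prenyl group are stable to aqueous KOH at room temperature.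

Step 5
Reactants: 6 (E)-1-[4-hydroxy-3,5-bis(methoxymethoxy)-2-(3-methylbut-2-en-1-yl)phenyl]-3-[4-(methoxymethoxy)phenyl]prop-2-en-1-one
Product: 8 (3S)-3-hydroxy-1-[4-hydroxy-3,5-bis(methoxymethoxy)-2-(3-methylbut-2-en-1-yl)phenyl]-3-[4-(methoxymethoxy)phenyl]propan-1-one, via β-boryl ketone 7 (not isolated)
Conditions: B2pin2 (1.2 equiv), Cu(OH)2 (5 mol %), chiral 6,6'-bis(1-hydroxy-2,2-dimethylpropyl)-2,2'-bipyridine (6 mol %), AcOH (6 mol %), H2O/THF, rt; then NaBO3·4H2O, THF/H2O, rt
Reagents that add atoms: bis(pinacolato)diboron CC1(C)OB(OC1(C)C)B1OC(C)(C)C(C)(C)O1 (boron of 7); sodium perborate [Na+].[Na+].O[B-]1(O)OO[B-](O)(O)OO1 (hydroxyl oxygen of 8)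
Why: Copper-catalysed enantioselective conjugate borylation of the enone (the ligand antipode decides the face) followed by oxidation of the C–B bond with retention should set the future C2 stereocentre as the S carbinol under near-neutral conditions that spare the free phenol.

Step 6
Reactants: 8 (3S)-3-hydroxy-1-[4-hydroxy-3,5-bis(methoxymethoxy)-2-(3-methylbut-2-en-1-yl)phenyl]-3-[4-(methoxymethoxy)phenyl]propan-1-one
Product: 9 (2S)-7,9-bis(methoxymethoxy)-2-[4-(methoxymethoxy)phenyl]-6-(3-methylbut-2-en-1-yl)-1-oxaspiro[4.5]deca-6,9-diene-4,8-dione (both epimers at spiro C5)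
Conditions: PhI(OAc)2 (1.1 equiv), (CF3)2CHOH/CH2Cl2, −20 → 0 °C
Reagents that add atoms: none
Why: Iodine(III)-mediated oxidative dearomatisation of the 2,6-dialkoxyphenol with 5-exo capture of the para (ipso) carbon by the C3 hydroxyl (oxidative spiroetherification) should give the p-quinol ether; the C–O bond at the stereocentre is not broken, so S is kept, and the ortho prenyl group twists the acyl group out of conjugation, which should ease attack at the acyl-bearing carbon.

Step 7
Reactants: 9 (2S)-7,9-bis(methoxymethoxy)-2-[4-(methoxymethoxy)phenyl]-6-(3-methylbut-2-en-1-yl)-1-oxaspiro[4.5]deca-6,9-diene-4,8-dione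
Product: 11 nirurinetin, via tris-MOM flavanone 10 (not isolated)
Conditions: BF3·OEt2 (0.3 equiv), CH2Cl2, −40 → 0 °C; then 3 M HCl in MeOH, 40 °C
Reagents that add atoms: none
Why: BF3 binds the dienone carbonyl of 9 and generates a hydroxypentadienyl cation; the acyl carbon C4 then shifts from the spiro carbon (future C8a) to the neighbouring unsubstituted carbon (future C4a), the migration origin being stabilised as an oxocarbenium ion by O1, and loss of the C4a proton aromatises ring A, so the five-membered ring O1–C2–C3–C4–C8a becomes the six-membered pyranone by insertion of C4a. The closest known reaction type is the dienone–phenol rearrangement with acyl migration, as in the acid-induced ring expansion of spirodienone ethers and lactones made by phenol dearomatisation. No ring is closed by cyclisation: the pyranone arises by a suprafacial 1,2-shift (ring expansion by one atom), and methanolic HCl then removes the three MOM groups by acetal exchange. No new stereocentre forms; C2 from step 5 keeps its S configuration because none of its bonds is broken, and the spiro centre (both epimers) is destroyed. Two selectivities are needed: acyl rather than O1 must migrate, which follows because only acyl migration leaves a cation stabilised by the ring oxygen, and migration must go to C4a rather than to the prenyl-bearing C8, which follows because only the C–H terminus can lose a proton and aromatise while the other shift is reversible. Low temperature and a catalytic Lewis acid should keep the benzylic C2–O1 bond and the prenyl group intact before the short, mild HCl treatment.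

Compound list
1 | 3',4',5'-trihydroxyacetophenone | CC(=O)c1cc(O)c(O)c(O)c1 | starting material
2 | 1-[4-hydroxy-3,5-bis(methoxymethoxy)phenyl]ethan-1-one | CC(=O)c1cc(OCOC)c(O)c(OCOC)c1 | intermediate
3 | 1-[2-bromo-4-hydroxy-3,5-bis(methoxymethoxy)phenyl]ethan-1-one | CC(=O)c1cc(OCOC)c(O)c(OCOC)c1Br | intermediate
4 | 1-[4-hydroxy-3,5-bis(methoxymethoxy)-2-(3-methylbut-2-en-1-yl)phenyl]ethan-1-one | CC(=O)c1cc(OCOC)c(O)c(OCOC)c1CC=C(C)C | intermediate
5 | 4-(methoxymethoxy)benzaldehyde | COCOc1ccc(C=O)cc1 | starting material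
6 | (E)-1-[4-hydroxy-3,5-bis(methoxymethoxy)-2-(3-methylbut-2-en-1-yl)phenyl]-3-[4-(methoxymethoxy)phenyl]prop-2-en-1-one | COCOc1ccc(/C=C/C(=O)c2cc(OCOC)c(O)c(OCOC)c2CC=C(C)C)cc1 | intermediate
7 | (3S)-1-[4-hydroxy-3,5-bis(methoxymethoxy)-2-(3-methylbut-2-en-1-yl)phenyl]-3-[4-(methoxymethoxy)phenyl]-3-(4,4,5,5-tetramethyl-1,3,2-dioxaborolan-2-yl)propan-1-one | CC1(C)OB(OC1(C)C)[C@@H](CC(=O)c1cc(OCOC)c(O)c(OCOC)c1CC=C(C)C)c1ccc(OCOC)cc1 | intermediate (not isolated)
8 | (3S)-3-hydroxy-1-[4-hydroxy-3,5-bis(methoxymethoxy)-2-(3-methylbut-2-en-1-yl)phenyl]-3-[4-(methoxymethoxy)phenyl]propan-1-one | O[C@@H](CC(=O)c1cc(OCOC)c(O)c(OCOC)c1CC=C(C)C)c1ccc(OCOC)cc1 | intermediate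
9 | (2S)-7,9-bis(methoxymethoxy)-2-[4-(methoxymethoxy)phenyl]-6-(3-methylbut-2-en-1-yl)-1-oxaspiro[4.5]deca-6,9-diene-4,8-dione | COCOC1=C(CC=C(C)C)C2(C=C(OCOC)C1=O)O[C@H](c1ccc(OCOC)cc1)CC2=O | intermediate
10 | (2S)-6-hydroxy-5,7-bis(methoxymethoxy)-2-[4-(methoxymethoxy)phenyl]-8-(3-methylbut-2-en-1-yl)-2,3-dihydro-4H-chromen-4-one | COCOc1c(CC=C(C)C)c2O[C@H](c3ccc(OCOC)cc3)CC(=O)c2c(OCOC)c1O | intermediate (not isolated)
11 | nirurinetin, (2S)-5,6,7-trihydroxy-2-(4-hydroxyphenyl)-8-(3-methylbut-2-en-1-yl)-2,3-dihydro-4H-chromen-4-one | CC(C)=CCc1c(O)c(O)c(O)c2c1O[C@H](c1ccc(O)cc1)CC2=O | target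

Total step count: 7. Longest linear sequence: 7 steps (1 → 11); aldehyde 5 enters at step 4.

Steps most likely to fail

Step 6. Capture of the oxidised phenol at the acyl-bearing para carbon may be too slow, so that acetate or solvent adds at the MOM-oxy-bearing ortho carbons, or the benzylic carbinol ionises in the fluorinated solvent. The fallback sets out from 8 and comes back at 9, and runs the spirocyclisation at the alcohol oxidation level. NaBH4 (MeOH, 0 °C) reduces the ketone to (3S)-1-[4-hydroxy-3,5-bis(methoxymethoxy)-2-(3-methylbut-2-en-1-yl)phenyl]-3-[4-(methoxymethoxy)phenyl]propane-1,3-diol F1 (both C1 epimers), so that the para carbon carries an sp3 carbinol and no acyl group. PhI(OAc)2 in (CF3)2CHOH/CH2Cl2 should then give, by 5-exo capture through the C3 hydroxyl, (2S)-4-hydroxy-7,9-bis(methoxymethoxy)-2-[4-(methoxymethoxy)phenyl]-6-(3-methylbut-2-en-1-yl)-1-oxaspiro[4.5]deca-6,9-dien-8-one F2. Dess–Martin periodinane oxidises the C4 hydroxyl of F2 to the ketone 9.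

Step 7. Heterolysis of the benzylic C2–O1 bond may compete with the acyl shift (loss of enantiopurity or ring opening), and acid may cyclise the prenyl group onto the neighbouring hydroxyl while rearrangement and deprotection share one pot. The fallback sets out from 2 and comes back at 10; it moves the ring expansion ahead of prenyl introduction, so each acid-triggered event is run alone.
- 2 and 5 under the conditions of step 4 give (E)-1-[4-hydroxy-3,5-bis(methoxymethoxy)phenyl]-3-[4-(methoxymethoxy)phenyl]prop-2-en-1-one F3.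
- Borylation and oxidation as in step 5 give, via (3S)-1-[4-hydroxy-3,5-bis(methoxymethoxy)phenyl]-3-[4-(methoxymethoxy)phenyl]-3-(4,4,5,5-tetramethyl-1,3,2-dioxaborolan-2-yl)propan-1-one F4 (not isolated), the aldol (3S)-3-hydroxy-1-[4-hydroxy-3,5-bis(methoxymethoxy)phenyl]-3-[4-(methoxymethoxy)phenyl]propan-1-one F5.
- Oxidation as in step 6 gives the symmetrical spirodienone (2S)-7,9-bis(methoxymethoxy)-2-[4-(methoxymethoxy)phenyl]-1-oxaspiro[4.5]deca-6,9-diene-4,8-dione F6, which has only one kind of migration terminus.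
- BF3·OEt2 alone (CH2Cl2, −40 °C) gives, isolated, (2S)-6-hydroxy-5,7-bis(methoxymethoxy)-2-[4-(methoxymethoxy)phenyl]-2,3-dihydro-4H-chromen-4-one F7.
- NIS (MeCN, 0 °C) iodinates C8, the only open position of ring A, to give (2S)-6-hydroxy-8-iodo-5,7-bis(methoxymethoxy)-2-[4-(methoxymethoxy)phenyl]-2,3-dihydro-4H-chromen-4-one F8.
- Stille coupling with tributyl(3-methylbut-2-en-1-yl)stannane (Pd(PPh3)4, DMF, 80 °C) gives 10, which is then deprotected on its own with HCl in MeOH to 11.

Step 1. Regiocontrol in the trianion alkylation may be lost (alkylation of the 4-oxide, over-alkylation), and the electron-rich trianion may be oxidised by air. The fallback sets out from 1 and comes back at 2; it protects the most acidic 4-OH temporarily. Allyl bromide (1.0 equiv), KHCO3, DMF gives 1-[3,5-dihydroxy-4-(prop-2-en-1-yloxy)phenyl]ethan-1-one F9. MOMCl with i-Pr2NEt gives 1-[3,5-bis(methoxymethoxy)-4-(prop-2-en-1-yloxy)phenyl]ethan-1-one F10. Pd(PPh3)4 with morpholine removes the allyl group to give 2.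

Further compounds
F1 | step 6 | (3S)-1-[4-hydroxy-3,5-bis(methoxymethoxy)-2-(3-methylbut-2-en-1-yl)phenyl]-3-[4-(methoxymethoxy)phenyl]propane-1,3-diol | O[C@@H](CC(O)c1cc(OCOC)c(O)c(OCOC)c1CC=C(C)C)c1ccc(OCOC)cc1
F2 | step 6 | (2S)-4-hydroxy-7,9-bis(methoxymethoxy)-2-[4-(methoxymethoxy)phenyl]-6-(3-methylbut-2-en-1-yl)-1-oxaspiro[4.5]deca-6,9-dien-8-one | COCOC1=C(CC=C(C)C)C2(C=C(OCOC)C1=O)O[C@H](c1ccc(OCOC)cc1)CC2O
F3 | step 7 | (E)-1-[4-hydroxy-3,5-bis(methoxymethoxy)phenyl]-3-[4-(methoxymethoxy)phenyl]prop-2-en-1-one | COCOc1ccc(/C=C/C(=O)c2cc(OCOC)c(O)c(OCOC)c2)cc1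
F4 | step 7 | (3S)-1-[4-hydroxy-3,5-bis(methoxymethoxy)phenyl]-3-[4-(methoxymethoxy)phenyl]-3-(4,4,5,5-tetramethyl-1,3,2-dioxaborolan-2-yl)propan-1-one | CC1(C)OB(OC1(C)C)[C@@H](CC(=O)c1cc(OCOC)c(O)c(OCOC)c1)c1ccc(OCOC)cc1
F5 | step 7 | (3S)-3-hydroxy-1-[4-hydroxy-3,5-bis(methoxymethoxy)phenyl]-3-[4-(methoxymethoxy)phenyl]propan-1-one | O[C@@H](CC(=O)c1cc(OCOC)c(O)c(OCOC)c1)c1ccc(OCOC)cc1
F6 | step 7 | (2S)-7,9-bis(methoxymethoxy)-2-[4-(methoxymethoxy)phenyl]-1-oxaspiro[4.5]deca-6,9-diene-4,8-dione | COCOC1=CC2(C=C(OCOC)C1=O)O[C@H](c1ccc(OCOC)cc1)CC2=O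
F7 | step 7 | (2S)-6-hydroxy-5,7-bis(methoxymethoxy)-2-[4-(methoxymethoxy)phenyl]-2,3-dihydro-4H-chromen-4-one | COCOc1cc2O[C@H](c3ccc(OCOC)cc3)CC(=O)c2c(OCOC)c1O
F8 | step 7 | (2S)-6-hydroxy-8-iodo-5,7-bis(methoxymethoxy)-2-[4-(methoxymethoxy)phenyl]-2,3-dihydro-4H-chromen-4-one | COCOc1c(I)c2O[C@H](c3ccc(OCOC)cc3)CC(=O)c2c(OCOC)c1O
F9 | step 1 | 1-[3,5-dihydroxy-4-(prop-2-en-1-yloxy)phenyl]ethan-1-one | CC(=O)c1cc(O)c(OCC=C)c(O)c1
F10 | step 1 | 1-[3,5-bis(methoxymethoxy)-4-(prop-2-en-1-yloxy)phenyl]ethan-1-one | CC(=O)c1cc(OCOC)c(OCC=C)c(OCOC)c1
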